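**Plan**

1. Numbering (germacrane): ring C1–C10; C11(=C13)–C12(=O)–O8 is the methylene lactone on C7/C8; C15(=O)–O6 is the butenolide on C4/C6; C14 sits on C10. Retrosynthetic cuts, in order: C14–O (hydration of a C10=C14 methylene); C12–O8 together with C8–C9 (allylmetal plus C8 aldehyde, then lactonisation); the C3–O acyl bond; C12 oxidation level and C13 (methylenation); C6–C7 (silyloxyfuran plus enal); C4=C5 (RCM); C3–C4 (Morita–Baylis–Hillman); C1–C2 (enolate alkylation).
2. Forward: the chain C3–C2–C1–C10(=CH2)–CH2Cl is made first; the butenolide ring follows (C3–C4, then C4=C5); the C6–C7 bond adds the C7/C8/C11/C12 unit; the acrylate ester and the isobutyrate are installed; the ten-membered carbocycle and the α-methylene-γ-lactone close together in the key step; the C14 hydroxyl comes last.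
3. Enabling feature: C9 is a CH2 between the carbinol carbon C8 and C10, the carbon that carries C14. C9–C10–C14 is therefore a 2-substituted allyl unit and C8–C9 is the bond of an allylmetal-to-aldehyde addition. O8 lies γ to the C12 carbonyl, so the new alkoxide closes the five-membered lactone, and the C14 oxygen is returned by hydroboration of the exocyclic alkene left on C10.
4. Stereochemistry: C3 from the chiral amine catalyst (step 3); C7 and C6 from the imidazolidinone catalyst (step 7); C8 by substrate control from C7/C6 in the ring closure (step 13); C10 by substrate-controlled hydroboration (step 14).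

Key step: step 13

Assumption: 1, 2, 6, 8, 12 and all reagents and catalysts are commercially available or known; the sense of induction of the two organocatalysts (steps 3 and 7) is taken by analogy with their reactions of simple aldehydes and enals.

**Route**

Step 1
Reactants: 1 ethyl acetate; 2 3-chloro-2-(chloromethyl)prop-1-ene
Product: 4 ethyl 4-(chloromethyl)pent-4-enoate, via lithium enolate 3 (not isolated)
Conditions: LDA, THF, −78 °C; then 2 (3 equiv), DMPU, −78 → 0 °C
Reagents that add atoms: none
Why: The kinetic lithium enolate of ethyl acetate displaces one allylic chloride of the symmetrical dichloride (ester enolate alkylation; SN2 and SN2' give the same product) and the excess of 2 suppresses a second alkylation.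

Step 2
Reactants: 4 ethyl 4-(chloromethyl)pent-4-enoate
Product: 5 4-(chloromethyl)pent-4-enal
Conditions: DIBAL-H (1.1 equiv), CH2Cl2, −78 °C; aq. Rochelle salt
Reagents that add atoms: none
Why: DIBAL-H at −78 °C stops at the aluminium hemiacetal, which gives the aldehyde on work-up, while the allylic chloride and the alkene are untouched (partial reduction of an ester).

Step 3
Reactants: 5 4-(chloromethyl)pent-4-enal; 6 1,1,1,3,3,3-hexafluoropropan-2-yl acrylate
Product: 7 1,1,1,3,3,3-hexafluoropropan-2-yl (3S)-6-(chloromethyl)-3-hydroxy-2-methylidenehept-6-enoate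
Conditions: α-isocupreine (10 mol %), DMF, −55 °C
Reagents that add atoms: none
Why: Morita–Baylis–Hillman reaction of the activated acrylate 6 under chiral tertiary-amine catalysis: the phenolic OH of the catalyst hydrogen-bonds the zwitterionic aldol adduct so that only one diastereomeric betaine eliminates productively, which should set C3 as S (the quinidine-derived pseudoenantiomer should give R).

Step 4
Reactants: 7 the hexafluoroisopropyl ester; 8 allyl alcohol
Product: 9 prop-2-en-1-yl (3S)-6-(chloromethyl)-3-hydroxy-2-methylidenehept-6-enoate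
Conditions: allyl alcohol (10 equiv), Et3N, CH2Cl2, rt
Reagents that add atoms: none
Why: The hexafluoroisopropyl ester is an activated ester, so base-mediated transesterification with allyl alcohol is fast at room temperature and leaves the secondary carbinol and the allylic chloride alone (acyl substitution).

Step 5
Reactants: 9 the allyl ester
Product: 10 3-[(1S)-5-(chloromethyl)-1-hydroxyhex-5-en-1-yl]furan-2(5H)-one
Conditions: second-generation Grubbs catalyst (5 mol %), CH2Cl2, 40 °C
Reagents that add atoms: none
Why: Ring-closing metathesis between the allyl ester vinyl group and the acrylate methylene closes the five-membered butenolide with loss of ethene, whereas the 2-(chloromethyl)allyl alkene could only give a tetrasubstituted or medium-ring alkene and stays out.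

Step 6
Reactants: 10 the butenolide
Product: 11 trimethyl({3-[(1S)-5-(chloromethyl)-1-[(trimethylsilyl)oxy]hex-5-en-1-yl]furan-2-yl}oxy)silane
Conditions: TMSOTf (2.4 equiv), Et3N (3 equiv), CH2Cl2, 0 °C; used crude
Reagents that add atoms: trimethylsilyl trifluoromethanesulfonate, C[Si](C)(C)OS(=O)(=O)C(F)(F)F
Why: TMSOTf/Et3N enolises the butenolide at the γ-CH2 to the aromatic 2-silyloxyfuran and silylates the carbinol in the same operation (silyl dienol ether formation), the silyl ether being a poor leaving group next to the electron-rich furan.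

Step 7
Reactants: 11 the bis-silyl furan; 12 (E)-4,4-dimethoxybut-2-enal
Product: 14 (3R)-3-[(2R)-4-[(1S)-5-(chloromethyl)-1-hydroxyhex-5-en-1-yl]-5-oxo-2,5-dihydrofuran-2-yl]-4,4-dimethoxybutanal, via silyl ether 13 (not isolated)
Conditions: (2S,5S)-5-benzyl-2-tert-butyl-3-methylimidazolidin-4-one (20 mol %), 2,4-dinitrobenzoic acid (20 mol %), CH2Cl2, H2O (2 equiv), −40 °C; then aq. citric acid, THF, 0 °C
Reagents that add atoms: none
Why: Vinylogous Mukaiyama–Michael addition under iminium catalysis: the imidazolidinone condenses with enal 12, its benzyl and tert-butyl groups shield one face of the (E)-iminium so that furan C5 should add to the open face of the β-carbon and set C7 (by analogy with additions of π-nucleophiles to simple enals), the open transition state sets C6 relative to C7 with the co-acid and solvent as tuning handles, and the acidic work-up frees the C3 hydroxyl.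

Step 8
Reactants: 14 the aldehyde
Product: 15 (3R)-3-[(2R)-4-[(1S)-5-(chloromethyl)-1-hydroxyhex-5-en-1-yl]-5-oxo-2,5-dihydrofuran-2-yl]-4,4-dimethoxy-2-methylidenebutanal
Conditions: 37 % aq. CH2O, pyrrolidine (10 mol %), EtCO2H (10 mol %), i-PrOH, 45 °C
Reagents that add atoms: formaldehyde, C=O
Why: Amine-catalysed Mannich condensation of the α-CH2 aldehyde with formaldehyde followed by elimination gives the 2-substituted acrolein (organocatalytic α-methylenation), and C7 is not enolised because it is β to the aldehyde.

Step 9
Reactants: 15 the enal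
Product: 16 (3R)-3-[(2R)-4-[(1S)-5-(chloromethyl)-1-hydroxyhex-5-en-1-yl]-5-oxo-2,5-dihydrofuran-2-yl]-4,4-dimethoxy-2-methylidenebutanoic acid
Conditions: NaClO2, NaH2PO4, 2-methyl-2-butene, t-BuOH/H2O, 0 °C → rt
Reagents that add atoms: sodium chlorite, [Na+].[O-]Cl=O
Why: Pinnick oxidation converts the enal into the acrylic acid in a phosphate buffer that should spare the acetal, the free carbinol and the alkenes (hypochlorous acid is trapped by 2-methyl-2-butene).

Step 10
Reactants: 16 the acid
Product: 17 methyl (3R)-3-[(2R)-4-[(1S)-5-(chloromethyl)-1-hydroxyhex-5-en-1-yl]-5-oxo-2,5-dihydrofuran-2-yl]-4,4-dimethoxy-2-methylidenebutanoate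
Conditions: TMSCHN2, MeOH/toluene, 0 °C
Reagents that add atoms: (trimethylsilyl)diazomethane, C[Si](C)(C)C=[N+]=[N-]
Why: Methylation of the carboxylic acid with (trimethylsilyl)diazomethane in methanol is fast and neutral, and the ester is needed because a free acid would protonate the organochromium of step 13.

Step 11
Reactants: 17 the hydroxy ester
Product: 18 methyl (3R)-3-[(2R)-4-[(1S)-5-(chloromethyl)-1-(2-methylpropanoyloxy)hex-5-en-1-yl]-5-oxo-2,5-dihydrofuran-2-yl]-4,4-dimethoxy-2-methylidenebutanoate
Conditions: i-PrCOCl, pyridine, CH2Cl2, 0 °C → rt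
Reagents that add atoms: 2-methylpropanoyl chloride, CC(C)C(Cl)=O
Why: Acylation of the secondary C3 carbinol with the acid chloride installs the isobutyrate of the target before the aldehyde is unmasked, pyridine (not a stronger nucleophilic catalyst) being used to avoid SN2' displacement of the new allylic ester on the butenolide (nucleophilic acyl substitution).

Step 12
Reactants: 18 the acetal
Product: 19 methyl (3R)-3-[(2R)-4-[(1S)-5-(chloromethyl)-1-(2-methylpropanoyloxy)hex-5-en-1-yl]-5-oxo-2,5-dihydrofuran-2-yl]-2-methylidene-4-oxobutanoate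
Conditions: TFA/H2O/CH2Cl2 (1:1:10), 0 °C; used crude
Reagents that add atoms: water, O
Why: Acid-catalysed hydrolysis of the dimethyl acetal releases the C8 aldehyde under non-basic conditions, which matters because its α-hydrogen at C7 is flanked by a β-acyloxy leaving group (O6) and the acrylate, so the aldehyde is used at once.

Step 13
Reactants: 19 the chloro aldehyde
Product: 22 (3S,6R,7S,8R)-3-(2-methylpropanoyloxy)germacra-4Z,10(14),11(13)-triene-12,8:15,6-diolide, via allylchromium dichloride 20 (not isolated), via hydroxy ester 21 (not isolated)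
Conditions: CrCl2 (8 equiv), THF/DMF (3:1), 0.002 M, slow addition of 19, rt; aq. NH4Cl; then PPTS (cat.), CH2Cl2, rt
Reagents that add atoms: none
Why: Two equivalents of CrCl2 insert into the allylic C–Cl bond to give the 2-substituted allylchromium 20 (trivalent chromium) with two equivalent CH2 termini, which adds to the C8 aldehyde through a chair, six-membered Zimmerman–Traxler transition state, forming C8–C9 and leaving the exocyclic C10=C14 methylene. The closest known reaction type is the intramolecular Nozaki–Hiyama–Kishi allylation (Barbier-type macrocyclisation), which is known to close ten-membered carbocycles. The ten-membered carbocycle closes by 10-exo-trig addition to the carbonyl, and the γ-lactone then closes by 5-exo-trig attack of the C8 chromium alkoxide on the C12 methyl ester (completed by PPTS). The new stereocentre C8 is controlled by C7: in the Felkin–Anh arrangement the ring bond C6–C7 is antiperiplanar to the forming C8–C9 bond and the acrylate carbon C11 lies next to the carbonyl oxygen, which should give the 8R alkoxide with O8 trans to C11, the geometry of the trans-fused lactone, and 1,3-anti induction from the C6–O bond reinforces it. The step needs chemoselectivity for the aldehyde over two esters, a lactone and two enoates, which organochromium reagents provide, and ring closure over oligomerisation, which high dilution and slow addition secure.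

Step 14
Reactants: 22 the 10(14)-ene bis-lactone
Product: 24 (3S,6R,7S,8R,10R)-14-hydroxy-3-(2-methylpropanoyloxy)germacra-4Z,11(13)-diene-12,8:15,6-diolide (CNP0332805.1), via alkylborane 23 (not isolated)
Conditions: 9-BBN (1.5 equiv), THF, 0 °C → rt; then 30 % H2O2, pH 7 phosphate buffer, 0 °C → rt
Reagents that add atoms: hydrogen peroxide, OO
Why: 9-BBN adds to the electron-rich 1,1-disubstituted C10=C14 alkene with boron on C14 (Brown hydroboration, anti-Markovnikov) and is too bulky and electrophilic for the conjugated butenolide and α-methylene lactone; since both oxygen substituents that flank C10 across the ring (O8 on C8 and the isobutyrate on C3) lie on the α-face, the borane should deliver hydrogen to C10 from the β-face, placing C14 on the side of O8 (10R), and neutral peroxide oxidation with retention gives the primary alcohol.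

**Compound list**

1 | ethyl acetate | CCOC(C)=O | starting material
2 | 3-chloro-2-(chloromethyl)prop-1-ene | C=C(CCl)CCl | starting material
3 | lithium 1-ethoxyethen-1-olate (lithium enolate of 1) | [Li]OC(=C)OCC | intermediate (not isolated)
4 | ethyl 4-(chloromethyl)pent-4-enoate | CCOC(=O)CCC(=C)CCl | intermediate
5 | 4-(chloromethyl)pent-4-enal | O=CCCC(=C)CCl | intermediate
6 | 1,1,1,3,3,3-hexafluoropropan-2-yl acrylate | C=CC(=O)OC(C(F)(F)F)C(F)(F)F | starting material
7 | 1,1,1,3,3,3-hexafluoropropan-2-yl (3S)-6-(chloromethyl)-3-hydroxy-2-methylidenehept-6-enoate | ClCC(=C)CC[C@H](O)C(=C)C(=O)OC(C(F)(F)F)C(F)(F)F | intermediate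
8 | allyl alcohol | C=CCO | starting material
9 | prop-2-en-1-yl (3S)-6-(chloromethyl)-3-hydroxy-2-methylidenehept-6-enoate | ClCC(=C)CC[C@H](O)C(=C)C(=O)OCC=C | intermediate
10 | 3-[(1S)-5-(chloromethyl)-1-hydroxyhex-5-en-1-yl]furan-2(5H)-one | ClCC(=C)CC[C@H](O)C1=CCOC1=O | intermediate
11 | trimethyl({3-[(1S)-5-(chloromethyl)-1-[(trimethylsilyl)oxy]hex-5-en-1-yl]furan-2-yl}oxy)silane | ClCC(=C)CC[C@H](O[Si](C)(C)C)c1ccoc1O[Si](C)(C)C | intermediate
12 | (E)-4,4-dimethoxybut-2-enal | COC(OC)/C=C/C=O | starting material
13 | (3R)-3-[(2R)-4-[(1S)-5-(chloromethyl)-1-[(trimethylsilyl)oxy]hex-5-en-1-yl]-5-oxo-2,5-dihydrofuran-2-yl]-4,4-dimethoxybutanal | ClCC(=C)CC[C@H](O[Si](C)(C)C)C1=C[C@@H](OC1=O)[C@@H](CC=O)C(OC)OC | intermediate (not isolated)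
14 | (3R)-3-[(2R)-4-[(1S)-5-(chloromethyl)-1-hydroxyhex-5-en-1-yl]-5-oxo-2,5-dihydrofuran-2-yl]-4,4-dimethoxybutanal | ClCC(=C)CC[C@H](O)C1=C[C@@H](OC1=O)[C@@H](CC=O)C(OC)OC | intermediate
15 | (3R)-3-[(2R)-4-[(1S)-5-(chloromethyl)-1-hydroxyhex-5-en-1-yl]-5-oxo-2,5-dihydrofuran-2-yl]-4,4-dimethoxy-2-methylidenebutanal | ClCC(=C)CC[C@H](O)C1=C[C@@H](OC1=O)[C@@H](C(=C)C=O)C(OC)OC | intermediate
16 | (3R)-3-[(2R)-4-[(1S)-5-(chloromethyl)-1-hydroxyhex-5-en-1-yl]-5-oxo-2,5-dihydrofuran-2-yl]-4,4-dimethoxy-2-methylidenebutanoic acid | ClCC(=C)CC[C@H](O)C1=C[C@@H](OC1=O)[C@@H](C(=C)C(=O)O)C(OC)OC | intermediate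
17 | methyl (3R)-3-[(2R)-4-[(1S)-5-(chloromethyl)-1-hydroxyhex-5-en-1-yl]-5-oxo-2,5-dihydrofuran-2-yl]-4,4-dimethoxy-2-methylidenebutanoate | ClCC(=C)CC[C@H](O)C1=C[C@@H](OC1=O)[C@@H](C(=C)C(=O)OC)C(OC)OC | intermediate
18 | methyl (3R)-3-[(2R)-4-[(1S)-5-(chloromethyl)-1-(2-methylpropanoyloxy)hex-5-en-1-yl]-5-oxo-2,5-dihydrofuran-2-yl]-4,4-dimethoxy-2-methylidenebutanoate | ClCC(=C)CC[C@H](OC(=O)C(C)C)C1=C[C@@H](OC1=O)[C@@H](C(=C)C(=O)OC)C(OC)OC | intermediate
19 | methyl (3R)-3-[(2R)-4-[(1S)-5-(chloromethyl)-1-(2-methylpropanoyloxy)hex-5-en-1-yl]-5-oxo-2,5-dihydrofuran-2-yl]-2-methylidene-4-oxobutanoate | ClCC(=C)CC[C@H](OC(=O)C(C)C)C1=C[C@@H](OC1=O)[C@@H](C(=C)C(=O)OC)C=O | intermediate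
20 | allylchromium dichloride of 19 (CH2Cl of 19 replaced by CH2–CrCl2, trivalent chromium) | Cl[Cr](Cl)CC(=C)CC[C@H](OC(=O)C(C)C)C1=C[C@@H](OC1=O)[C@@H](C(=C)C(=O)OC)C=O | intermediate (not isolated)
21 | methyl (3S,6R,7S,8R)-8-hydroxy-3-(2-methylpropanoyloxy)germacra-4Z,10(14),11(13)-trien-15,6-olid-12-oate | COC(=O)C(=C)[C@H]1[C@H](O)CC(=C)CC[C@H](OC(=O)C(C)C)C2=C[C@H]1OC2=O | intermediate (not isolated)
22 | (3S,6R,7S,8R)-3-(2-methylpropanoyloxy)germacra-4Z,10(14),11(13)-triene-12,8:15,6-diolide | C=C1C(=O)O[C@@H]2CC(=C)CC[C@H](OC(=O)C(C)C)C3=C[C@@H](OC3=O)[C@@H]12 | intermediate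
23 | (3S,6R,7S,8R,10R)-14-(9-borabicyclo[3.3.1]nonan-9-yl)-3-(2-methylpropanoyloxy)germacra-4Z,11(13)-diene-12,8:15,6-diolide | C=C1C(=O)O[C@@H]2C[C@H](CB5C6CCCC5CCC6)CC[C@H](OC(=O)C(C)C)C3=C[C@@H](OC3=O)[C@@H]12 | intermediate (not isolated)
24 | (3S,6R,7S,8R,10R)-14-hydroxy-3-(2-methylpropanoyloxy)germacra-4Z,11(13)-diene-12,8:15,6-diolide (CNP0332805.1) | C=C1C(=O)O[C@@H]2C[C@H](CO)CC[C@H](OC(=O)C(C)C)C3=C[C@@H](OC3=O)[C@@H]12 | target

**Summary**

Total step count: 14.
Longest linear sequence: 14 steps (1 and 2 to 24; the route is linear).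

Steps most likely to fail:

1. Step 13. Intermolecular coupling (oligomerisation) may outrun the strained ten-membered closure, or insertion of CrCl2 into the allylic chloride may be slow. Fallback: setting out from 19, the bond-forming species is changed from a stoichiometric, heterogeneous organochromium to a catalytically generated allylzinc. Pd(PPh3)4 (catalytic zerovalent palladium) should ionise the primary allylic chloride much faster than the hindered, conjugated C3 isobutyrate, and Et2Zn transmetalates the π-allylpalladium chloride to a nucleophilic allylzinc (umpolung), a closure of the kind known for ten-membered carbocycles. In dilute THF at rt this adds to the C8 aldehyde to give 21, which lactonises with PPTS to 22, where the route is rejoined. This fallback makes no new compound (F0).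

2. Step 14. The borane may attack the α-face of the C10=C14 alkene, or reduction of the α-methylene lactone may compete. Fallback: setting out from 22, mCPBA/NaHCO3 (CH2Cl2, 0 °C) epoxidises the only electron-rich alkene from that same α-face to the (10R)-10,14-epoxide of 22 F1. Methylaluminium bis(4-bromo-2,6-di-tert-butylphenoxide) (CH2Cl2, −78 °C) then opens the tertiary C10–O bond with a 1,2-hydride shift from C14 and inversion at C10 (Meinwald rearrangement) to the (10R)-14-oxo analogue of 24 F2. An α-face epoxidation therefore gives the C10 configuration opposite to that of an α-face hydroboration. Luche reduction (NaBH4, CeCl3·7H2O, MeOH, −78 °C) of the aldehyde, which is much faster than conjugate reduction of the methylene lactone, gives 24, where the route is rejoined.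

3. Step 7. Simple diastereoselectivity between C6 and C7 may be poor, or the C3 silyl ether next to the silyloxyfuran may ionise under the acidic conditions.

Further compounds
F0 | step 13 | none | none
F1 | step 14 | (3S,6R,7S,8R,10R)-10,14-epoxy-3-(2-methylpropanoyloxy)germacra-4Z,11(13)-diene-12,8:15,6-diolide (epoxide oxygen on the face of O8) | C=C1C(=O)O[C@@H]2C[C@@]4(CO4)CC[C@H](OC(=O)C(C)C)C3=C[C@@H](OC3=O)[C@@H]12
F2 | step 14 | (3S,6R,7S,8R,10R)-3-(2-methylpropanoyloxy)-14-oxogermacra-4Z,11(13)-diene-12,8:15,6-diolide | C=C1C(=O)O[C@@H]2C[C@H](C=O)CC[C@H](OC(=O)C(C)C)C3=C[C@@H](OC3=O)[C@@H]12
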